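The isoindolinone benzo ring carries the lactam carbonyl carbon (C3, on C3a) and the spiro N,O-ketal carbon (C1, on C7a) on adjacent ring atoms, with the methoxy group on C7 next to C7a. This pattern is that of a 3-methoxybenzyne trapped by a carbon nucleophile at C3a and a carbon electrophile at C7a. The key step is a three-component coupling of 3-methoxybenzyne, 2-isocyanoethyl acetate and a 1,8-naphtholactone that already holds the naphthalene C–C and peri C–O bonds of the spiro carbon. It forms both aryl–carbon bonds and gives a spiro imidate, which a chiral phosphoric acid then isomerises to the lactam with control of the spiro centre.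

Key step: step 7

Assumption: the spiro carbon of the target is (R) (priorities O > N > C7a > C2a'), the hand of the phosphoric acid that delivers it is to be fixed in the first run of step 8, and compounds 1, 2, 9 and 12 are taken as purchasable.

Step 1
Reactants: 1 1-(furan-2-yl)propan-2-one; 2 dimethyl acetylenedicarboxylate
Product: 4 dimethyl 3-hydroxy-6-(2-oxopropyl)phthalate, via oxanorbornadiene adduct 3 (not isolated)
Conditions: neat, 60 °C; then BF3·OEt2 (20 mol %), CH2Cl2, 0 °C to rt
Reagents that add atoms: none
Why: Diels–Alder addition of the furan to the acetylenic diester gives the oxygen-bridged adduct 3 (racemic, its bridgehead centres are lost), and the Lewis acid opens the bridge at the alkyl-bearing bridgehead, after which a 1,2-hydride shift and enolisation give the 3-hydroxyphthalate with the side chain para to the hydroxyl, as known for furan/acetylenedicarboxylate adducts.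

Step 2
Reactants: 4 dimethyl 3-hydroxy-6-(2-oxopropyl)phthalate
Product: 5 dimethyl 3-(allyloxy)-6-(2-oxopropyl)phthalate
Conditions: allyl bromide, K2CO3 (1.1 equiv), acetone, 40 °C
Reagents that add atoms: allyl bromide, C=CCBr
Why: Williamson etherification; with one equivalent of carbonate only the phenol, far more acidic than the benzylic ketone CH2, is deprotonated, so O-allylation should prevail over C-alkylation.

Step 3
Reactants: 5 dimethyl 3-(allyloxy)-6-(2-oxopropyl)phthalate
Product: 6 dimethyl 3-(allyloxy)-6-(2-methylallyl)phthalate
Conditions: Zn, CH2Br2, TiCl4, THF/CH2Cl2, 0 °C to rt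
Reagents that add atoms: dibromomethane, BrCBr
Why: Takai–Lombardo methylenation; the non-basic methylene reagent made from Zn, CH2Br2 and TiCl4 olefinates the readily enolised benzylic ketone and should leave the two flanked methyl esters and the allyl ether untouched.

Step 4
Reactants: 6 dimethyl 3-(allyloxy)-6-(2-methylallyl)phthalate
Product: 8 3-(allyloxy)-7-methyl-2H-naphtho[1,8-bc]furan-2-one, via hydroxynaphthoate ester 7 (not isolated)
Conditions: LDA (LiN(iPr)2, 2.2 equiv), THF, −78 to 0 °C; aq. NH4Cl; then TsOH (cat.), PhMe, 80 °C
Reagents that add atoms: none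
Why: Carbanion-mediated naphthol annulation of an ortho-allyl benzoate: deprotonation of the benzylic, allylic CH2, attack of the terminal carbon of the allyl anion on the neighbouring ester (six-membered ring), loss of methoxide and enolisation give 1-naphthol 7, whose peri hydroxyl closes onto the remaining ester under acid.

Step 5
Reactants: 9 N-(2-hydroxyethyl)formamide
Product: 10 2-formamidoethyl acetate
Conditions: Ac2O, pyridine, DMAP (cat.), CH2Cl2, 0 °C to rt
Reagents that add atoms: acetic anhydride, CC(=O)OC(C)=O
Why: Standard O-acetylation of the primary alcohol; the formamide nitrogen should not be acylated under these conditions.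

Step 6
Reactants: 10 2-formamidoethyl acetate
Product: 11 2-isocyanoethyl acetate
Conditions: POCl3, Et3N, CH2Cl2, −20 to 0 °C
Reagents that add atoms: none
Why: Dehydration of an N-monosubstituted formamide with POCl3 and a tertiary amine is the standard isocyanide synthesis, and the acetate is inert to it.

Step 7
Reactants: 8 3-(allyloxy)-7-methyl-2H-naphtho[1,8-bc]furan-2-one; 11 2-isocyanoethyl acetate; 12 3-methoxy-2-(trimethylsilyl)phenyl trifluoromethanesulfonate
Product: 15 racemic spiro imidate 2-{[3'-(allyloxy)-7-methoxy-7'-methyl-3H-spiro[2-benzofuran-1,2'-naphtho[1,8-bc]furan]-3-ylidene]amino}ethyl acetate, via 3-methoxybenzyne 13 (not isolated), via nitrilium aryl anion 14 (not isolated)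
Conditions: KF, 18-crown-6, THF, 0 °C to rt; aq. NaHCO3 work-up, Et3N-deactivated silica
Reagents that add atoms: none
Why: Fluoride converts 12 into 3-methoxybenzyne 13, the isocyanide carbon of 11 adds to the aryne carbon meta to the methoxy group, the aryl anion of zwitterion 14, which sits ortho to that group, adds to the lactone carbonyl of 8, and the alkoxide so formed attacks the nitrilium carbon. The closest known reaction type is the three-component coupling of arynes, isocyanides and phenyl esters to phenoxy iminoisobenzofurans; in 8 the aryloxy group is tethered in the peri position, so it is retained as the naphthofuran ring and the ester carbon becomes the spiro carbon. The one ring closed is the five-membered cyclic imidate, by 5-exo-dig attack of oxygen on the nitrilium ion. The spiro carbon is the only new stereocentre and forms without control, which is of no consequence because step 8 ionises and resets it. The step needs regioselective addition to the unsymmetrical aryne, secured by the inductive effect and ring distortion of the 3-methoxy group that direct the nucleophile to the remote aryne carbon, and chemoselective capture of the aryl anion by 8 and not by the acetate of 11, secured by the strain and aryl ester character of the naphtholactone. Compound 8 is the limiting component, and 11 and 12 are used in excess.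

Step 8
Reactants: 15 racemic spiro imidate
Product: 16 2-[(1R)-3'-(allyloxy)-7-methoxy-7'-methyl-3-oxospiro[isoindoline-1,2'-naphtho[1,8-bc]furan]-2-yl]ethyl acetate
Conditions: TRIP (10 mol %, the enantiomer that gives the (1R) lactam), 4 Å molecular sieves, PhMe, −30 °C
Reagents that add atoms: none
Why: Proposed new method: the phosphoric acid (TRIP is 3,3'-bis(2,4,6-triisopropylphenyl)-1,1'-binaphthyl-2,2'-diyl hydrogen phosphate) protonates the basic imidate nitrogen, the bond from the imidate oxygen to the spiro carbon ionises to an oxocarbenium ion stabilised by the furan oxygen and the allyloxynaphthalene and paired with the chiral phosphate, and the secondary amide so released closes through nitrogen on one face to the more stable lactam; both enantiomers of 15 converge on the same equilibrating ion pairs, the much less basic lactam should not re-ionise, and so the (R) centre is set under catalyst control, the closest known reaction types being the acid-induced opening of phenoxy iminoisobenzofurans to ortho-keto benzamides and chiral phosphoric acid-catalysed enantioselective additions to the ions derived from 3-aryl-3-hydroxyisoindolinones.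

Step 9
Reactants: 16 2-[(1R)-3'-(allyloxy)-7-methoxy-7'-methyl-3-oxospiro[isoindoline-1,2'-naphtho[1,8-bc]furan]-2-yl]ethyl acetate
Product: 17 (1R)-3'-hydroxy-2-(2-hydroxyethyl)-7-methoxy-7'-methylspiro[isoindoline-1,2'-naphtho[1,8-bc]furan]-3-one
Conditions: Pd(PPh3)4 (5 mol %), K2CO3, MeOH, rt; pH 7 buffer work-up
Reagents that add atoms: none
Why: Tsuji–Trost-type deallylation, in which zerovalent palladium ionises the aryl allyl ether to a π-allyl complex that methoxide intercepts, runs in the same flask as carbonate-mediated methanolysis of the acetate; both are non-acidic, so the N,O-ketal centre, which can ionise only under acid, should not be scrambled.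

Compound list
1 | 1-(furan-2-yl)propan-2-one | CC(=O)Cc1ccco1 | starting material
2 | dimethyl acetylenedicarboxylate | COC(=O)C#CC(=O)OC | starting material
3 | dimethyl 1-(2-oxopropyl)-7-oxabicyclo[2.2.1]hepta-2,5-diene-2,3-dicarboxylate (racemic) | CC(=O)CC12C=CC(O1)C(C(=O)OC)=C2C(=O)OC | intermediate (not isolated)
4 | dimethyl 3-hydroxy-6-(2-oxopropyl)phthalate | COC(=O)c1c(O)ccc(CC(C)=O)c1C(=O)OC | intermediate
5 | dimethyl 3-(allyloxy)-6-(2-oxopropyl)phthalate | COC(=O)c1c(OCC=C)ccc(CC(C)=O)c1C(=O)OC | intermediate
6 | dimethyl 3-(allyloxy)-6-(2-methylallyl)phthalate | COC(=O)c1c(OCC=C)ccc(CC(C)=C)c1C(=O)OC | intermediate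
7 | methyl 2-(allyloxy)-8-hydroxy-6-methyl-1-naphthoate | COC(=O)c1c(OCC=C)ccc2cc(C)cc(O)c12 | intermediate (not isolated)
8 | 3-(allyloxy)-7-methyl-2H-naphtho[1,8-bc]furan-2-one | O=C1Oc2cc(C)cc3ccc(OCC=C)c1c23 | intermediate
9 | N-(2-hydroxyethyl)formamide | O=CNCCO | starting material
10 | 2-formamidoethyl acetate | CC(=O)OCCNC=O | intermediate
11 | 2-isocyanoethyl acetate | CC(=O)OCC[N+]#[C-] | intermediate
12 | 3-methoxy-2-(trimethylsilyl)phenyl trifluoromethanesulfonate | COc1cccc(OS(=O)(=O)C(F)(F)F)c1[Si](C)(C)C | starting material
13 | 3-methoxybenzyne | COC1=CC=CC#C1 | intermediate (not isolated)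
14 | 2-{[(2-acetoxyethyl)iminio]methylidyne}-6-methoxyphenyl anion (nitrilium aryl anion zwitterion) | COc1cccc(C#[N+]CCOC(C)=O)[c-]1 | intermediate (not isolated)
15 | 2-{[3'-(allyloxy)-7-methoxy-7'-methyl-3H-spiro[2-benzofuran-1,2'-naphtho[1,8-bc]furan]-3-ylidene]amino}ethyl acetate (racemic) | COc1cccc2c1C1(Oc3cc(C)cc4ccc(OCC=C)c1c34)OC2=NCCOC(C)=O | intermediate
16 | 2-[(1R)-3'-(allyloxy)-7-methoxy-7'-methyl-3-oxospiro[isoindoline-1,2'-naphtho[1,8-bc]furan]-2-yl]ethyl acetate | COc1cccc2c1[C@@]1(Oc3cc(C)cc4ccc(OCC=C)c1c34)N(CCOC(C)=O)C2=O | intermediate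
17 | (1R)-3'-hydroxy-2-(2-hydroxyethyl)-7-methoxy-7'-methylspiro[isoindoline-1,2'-naphtho[1,8-bc]furan]-3-one | COc1cccc2c1[C@@]1(Oc3cc(C)cc4ccc(O)c1c34)N(CCO)C2=O | target

Total step count: 9
Longest linear sequence: 7 (steps 1, 2, 3, 4, 7, 8, 9)

Steps most likely to fail

Step 8 (Proposed new method). The ring closure through nitrogen may show poor facial discrimination within the ion pair, or an uncatalysed acid-induced isomerisation (for example during isolation of 15) may bypass the catalyst. The fallback sets out from 15 and uses known chemistry only. Compound 15 is isomerised with an achiral acid (pyridinium p-toluenesulfonate, CH2Cl2, rt) to the racemic lactam 2-[3'-(allyloxy)-7-methoxy-7'-methyl-3-oxospiro[isoindoline-1,2'-naphtho[1,8-bc]furan]-2-yl]ethyl acetate F1. This is resolved by preparative chromatography on a chiral stationary phase (amylose tris(3,5-dimethylphenylcarbamate)), which sets aside the (1S)-enantiomer F2 and comes back to the route at 16.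

Step 7. The zwitterion may be consumed by a second molecule of aryne or isocyanide before it adds to the hindered, donor-substituted lactone carbonyl. Fluoride may also open the lactone, and the primary isocyanide may add sluggishly. The fallback sets out from 8 and makes the two aryl–carbon bonds in separate operations. 3-Methoxybenzoyl chloride and 2-[(tert-butyldimethylsilyl)oxy]ethanamine (Et3N, CH2Cl2) give N-{2-[(tert-butyldimethylsilyl)oxy]ethyl}-3-methoxybenzamide F3. Directed ortho-metalation (s-BuLi, 2.2 equiv, TMEDA, THF, −78 °C) should lithiate the position between the methoxy and amide groups, and addition of 8 gives the hydroxylactam 3-[2-(allyloxy)-8-hydroxy-6-methylnaphthalen-1-yl]-2-{2-[(tert-butyldimethylsilyl)oxy]ethyl}-3-hydroxy-4-methoxyisoindolin-1-one F4. Dehydrative spiro N,O-ketalisation with the chiral phosphoric acid of step 8, in whichever hand leads here to the 1R series (or with an achiral acid followed by resolution as above), gives the silyl ether (1R)-3'-(allyloxy)-2-{2-[(tert-butyldimethylsilyl)oxy]ethyl}-7-methoxy-7'-methylspiro[isoindoline-1,2'-naphtho[1,8-bc]furan]-3-one F5. Bu4NF in THF gives the alcohol (1R)-3'-(allyloxy)-2-(2-hydroxyethyl)-7-methoxy-7'-methylspiro[isoindoline-1,2'-naphtho[1,8-bc]furan]-3-one F6, and Pd(PPh3)4, K2CO3, MeOH removes the allyl group, which comes back to the route at 17.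

Step 4. The allyl anion may undergo intermolecular acylation (self-condensation), or the amide base may add to the esters, before the ring closes. The fallback sets out from 5 and replaces the carbanion annulation by a Claisen condensation. NaOMe in MeOH at reflux, then acidic work-up, should close the methyl ketone onto the neighbouring ester; the resulting naphthalene-1,3-diol lactonises through its peri hydroxyl to 3-(allyloxy)-7-hydroxy-2H-naphtho[1,8-bc]furan-2-one F7. Tf2O and pyridine give 3-(allyloxy)-7-methyl-free triflate 3-(allyloxy)-2-oxo-2H-naphtho[1,8-bc]furan-7-yl trifluoromethanesulfonate F8. Suzuki–Miyaura methylation (trimethylboroxine, Pd(dppf)Cl2, K3PO4, dioxane, 90 °C) comes back to the route at 8.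

Further compounds
F1 | step 8 | 2-[3'-(allyloxy)-7-methoxy-7'-methyl-3-oxospiro[isoindoline-1,2'-naphtho[1,8-bc]furan]-2-yl]ethyl acetate (racemic) | COc1cccc2c1C1(Oc3cc(C)cc4ccc(OCC=C)c1c34)N(CCOC(C)=O)C2=O
F2 | step 8 | 2-[(1S)-3'-(allyloxy)-7-methoxy-7'-methyl-3-oxospiro[isoindoline-1,2'-naphtho[1,8-bc]furan]-2-yl]ethyl acetate | COc1cccc2c1[C@]1(Oc3cc(C)cc4ccc(OCC=C)c1c34)N(CCOC(C)=O)C2=O
F3 | step 7 | N-{2-[(tert-butyldimethylsilyl)oxy]ethyl}-3-methoxybenzamide | COc1cccc(C(=O)NCCO[Si](C)(C)C(C)(C)C)c1
F4 | step 7 | 3-[2-(allyloxy)-8-hydroxy-6-methylnaphthalen-1-yl]-2-{2-[(tert-butyldimethylsilyl)oxy]ethyl}-3-hydroxy-4-methoxyisoindolin-1-one (racemic) | COc1cccc2c1C(O)(c1c(OCC=C)ccc3cc(C)cc(O)c13)N(CCO[Si](C)(C)C(C)(C)C)C2=O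
F5 | step 7 | (1R)-3'-(allyloxy)-2-{2-[(tert-butyldimethylsilyl)oxy]ethyl}-7-methoxy-7'-methylspiro[isoindoline-1,2'-naphtho[1,8-bc]furan]-3-one | COc1cccc2c1[C@@]1(Oc3cc(C)cc4ccc(OCC=C)c1c34)N(CCO[Si](C)(C)C(C)(C)C)C2=O
F6 | step 7 | (1R)-3'-(allyloxy)-2-(2-hydroxyethyl)-7-methoxy-7'-methylspiro[isoindoline-1,2'-naphtho[1,8-bc]furan]-3-one | COc1cccc2c1[C@@]1(Oc3cc(C)cc4ccc(OCC=C)c1c34)N(CCO)C2=O
F7 | step 4 | 3-(allyloxy)-7-hydroxy-2H-naphtho[1,8-bc]furan-2-one | O=C1Oc2cc(O)cc3ccc(OCC=C)c1c23
F8 | step 4 | 3-(allyloxy)-2-oxo-2H-naphtho[1,8-bc]furan-7-yl trifluoromethanesulfonate | O=C1Oc2cc(OS(=O)(=O)C(F)(F)F)cc3ccc(OCC=C)c1c23
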